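**Strategy.** Everything rests on one disconnection, O1–C8a of dihydropyran ring B. The rest of the C2 environment (the O1–C2 bond, the C2 methyl, C3–C4 and side-chain carbons C1'–C9') is already present as the tertiary vinyl carbinol of (S)-nerolidol. A palladium-catalysed aryl C–O coupling of that tertiary alcohol onto the C8a triflate of benzene ring A therefore closes ring B in one operation and never touches C2. The cyclisation substrate is the nerolidol-derived carbinol carrying a 2-triflyloxy-5-silyloxy-3,4-dimethylphenyl group on C4. The remaining C30 carbinol chain is then attached as an allyl sulfone across C9'–C10'.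

Key step: step 5

Remark (numbering): chroman atoms are O1, C2–C4, C4a, C5–C8, C8a (ring A benzene, ring B dihydropyran); the side chain is C1'–C33' counted from C2, with methyls on C4', C8', C12', C16', C20', C24', C28', C32'.
Remark (configuration): the target as drawn is (2S,24'S); both centres have the spatial arrangement of the (S)-nerolidol carbinol.
Remark (assumption): (S)-(+)-(E)-nerolidol of high optical purity and (2E,6E)-farnesyl bromide are purchased; the optical purity of the nerolidol and of the Sharpless epoxide caps the stereochemical purity at C2 and C24'.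
Remark (design): the C6 phenol is carried as a triisopropylsilyl ether, because a tert-butyldimethylsilyl aryl ether is prone to cleavage by the aqueous phosphate and the carbonate used in steps 4 and 5.

**Ring A building block**

Step 1
Reactants: 1 2,3-dimethylhydroquinone
Product: 2 2,3-dimethyl-4-(triisopropylsilyloxy)phenol
Conditions: TIPSCl (0.8 equiv), imidazole, DMF, 0 °C → rt
Reagents that add atoms: triisopropylsilyl chloride, CC(C)[Si](Cl)(C(C)C)C(C)C
Why: Silyl ether formation on a C2-symmetric diol, so either hydroxyl gives the same mono-ether and a deficit of silyl chloride limits bis-silylation; the bulky silyl group is chosen to survive the bases used later.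

Step 2
Reactants: 2 2,3-dimethyl-4-(triisopropylsilyloxy)phenol
Product: 3 6-iodo-2,3-dimethyl-4-(triisopropylsilyloxy)phenol
Conditions: NIS, p-TsOH (cat.), MeCN, 0 °C, dark
Reagents that add atoms: N-iodosuccinimide, O=C1CCC(=O)N1I
Why: Electrophilic aromatic iodination directed by the free hydroxyl, whose para position is blocked and whose only open ortho position is C6 (the future C4a), while the other ring CH sits next to the bulky silyl ether.

Step 3
Reactants: 3 6-iodo-2,3-dimethyl-4-(triisopropylsilyloxy)phenol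
Product: 4 6-iodo-2,3-dimethyl-4-(triisopropylsilyloxy)phenyl trifluoromethanesulfonate
Conditions: Tf2O, pyridine, CH2Cl2, 0 °C
Reagents that add atoms: trifluoromethanesulfonic anhydride, O=S(=O)(OS(=O)(=O)C(F)(F)F)C(F)(F)F
Why: O-Sulfonylation of the phenol turns the future C8a oxygen into a leaving group; the silyl ether and the aryl iodide are inert to these conditions.

**Precursor, ring closure and C9' activation**

Step 4
Reactants: 5 (S)-(+)-(E)-nerolidol; 4 6-iodo-2,3-dimethyl-4-(triisopropylsilyloxy)phenyl trifluoromethanesulfonate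
Product: 7 6-[(3S,6E)-3-hydroxy-3,7,11-trimethyldodeca-6,10-dien-1-yl]-2,3-dimethyl-4-(triisopropylsilyloxy)phenyl trifluoromethanesulfonate, via alkylborane 6 (not isolated)
Conditions: 9-BBN (2.2 equiv), THF, 0 °C → rt; then 4, PdCl2(dppf) (5 mol%), K3PO4 (aq), DMF, rt
Reagents that add atoms: none
Why: Chemoselective anti-Markovnikov hydroboration of the only monosubstituted olefin, followed by B-alkyl Suzuki–Miyaura coupling at the C–I bond, into which zerovalent palladium inserts much faster than into the neighbouring C–OTf bond; no bond to the carbinol carbon is touched.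

Step 5
Reactants: 7 6-[(3S,6E)-3-hydroxy-3,7,11-trimethyldodeca-6,10-dien-1-yl]-2,3-dimethyl-4-(triisopropylsilyloxy)phenyl trifluoromethanesulfonate
Product: 8 (2S)-2-[(3E)-4,8-dimethylnona-3,7-dien-1-yl]-2,7,8-trimethyl-6-(triisopropylsilyloxy)chroman
Conditions: Pd(OAc)2 (5 mol%), 2-(di-tert-butylphosphino)-1,1'-binaphthyl (6 mol%), Cs2CO3, toluene, 80 °C
Reagents that add atoms: none
Why: Zerovalent palladium formed in situ should insert into the C8a–OTf bond, the caesium alkoxide of the C2 carbinol then displaces triflate on divalent palladium, and C–O reductive elimination from the seven-membered aryl(alkoxo)palladacycle forges O1–C8a. The closest known reaction type is the palladium-catalysed intramolecular etherification of tertiary alcohols bearing an o-haloaryl group, run here with the triflate pseudohalide that aryl C–O couplings also accept. Ring B (O1–C2–C3–C4–C4a–C8a) closes in a 6-exo sense at the ipso carbon C8a. No stereocentre is created, and C2 keeps the nerolidol configuration because its C–O bond is never ionised and no cation arises next to the diene. The selectivity needed is reductive elimination over S–O cleavage of the triflate, arene reduction or β-hydride loss. The hydrogen-free carbinol carbon excludes the last, and the bulky electron-rich phosphine with the weak, sparingly soluble base Cs2CO3 should favour the first while sparing the silyl ether.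

Step 6
Reactants: 8 (2S)-2-[(3E)-4,8-dimethylnona-3,7-dien-1-yl]-2,7,8-trimethyl-6-(triisopropylsilyloxy)chroman
Product: 9 (2E,6E)-2,6-dimethyl-9-[(2S)-2,7,8-trimethyl-6-(triisopropylsilyloxy)chroman-2-yl]nona-2,6-dien-1-ol
Conditions: SeO2 (cat.), t-BuOOH, salicylic acid (cat.), CH2Cl2, 0 °C → rt, stopped at partial conversion
Reagents that add atoms: selenium dioxide, O=[Se]=O (delivers the oxygen and is turned over by tert-butyl hydroperoxide, CC(C)(C)OO)
Why: Riley allylic oxidation (ene reaction then [2,3]-shift), which should prefer the E-methyl of the exposed terminal isopropylidene group over the internal olefin and so deliver the (E)-allylic alcohol at C9'.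

Step 7
Reactants: 9 (2E,6E)-2,6-dimethyl-9-[(2S)-2,7,8-trimethyl-6-(triisopropylsilyloxy)chroman-2-yl]nona-2,6-dien-1-ol
Product: 10 (2S)-2-[(3E,7E)-9-bromo-4,8-dimethylnona-3,7-dien-1-yl]-2,7,8-trimethyl-6-(triisopropylsilyloxy)chroman
Conditions: CBr4, PPh3, CH2Cl2, −20 → 0 °C
Reagents that add atoms: carbon tetrabromide, BrC(Br)(Br)Br
Why: Appel bromination of a primary allylic alcohol under neutral conditions, which should proceed by SN2 at C9' without allylic transposition or loss of E geometry.

**C15 sulfone half (C10'–C21')**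

Step 8
Reactants: 11 (2E,6E)-farnesyl bromide
Product: 12 (2E,6E)-farnesyl phenyl sulfone
Conditions: PhSO2Na, DMF, rt
Reagents that add atoms: sodium benzenesulfinate, [Na+].[O-]S(=O)c1ccccc1
Why: SN2 S-alkylation of the sulfinate at the primary allylic carbon, a standard entry to prenyl sulfones that keeps the olefin geometry.

Step 9
Reactants: 12 (2E,6E)-farnesyl phenyl sulfone
Product: 13 (2E,6E,10E)-2,6,10-trimethyl-12-(phenylsulfonyl)dodeca-2,6,10-trien-1-ol
Conditions: SeO2 (cat.), t-BuOOH, salicylic acid (cat.), CH2Cl2, 0 °C → rt, stopped at partial conversion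
Reagents that add atoms: selenium dioxide, O=[Se]=O (delivers the oxygen and is turned over by tert-butyl hydroperoxide, CC(C)(C)OO)
Why: Riley oxidation at the terminal E-methyl; the olefin next to the sulfone is electronically deactivated and the terminal isopropylidene is the most accessible of the remaining two.

Step 10
Reactants: 13 (2E,6E,10E)-2,6,10-trimethyl-12-(phenylsulfonyl)dodeca-2,6,10-trien-1-ol
Product: 14 (2E,6E,10E)-12-bromo-3,7,11-trimethyldodeca-2,6,10-trien-1-yl phenyl sulfone
Conditions: CBr4, PPh3, CH2Cl2, −20 → 0 °C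
Reagents that add atoms: carbon tetrabromide, BrC(Br)(Br)Br
Why: Appel bromination of the primary allylic alcohol; the sulfone and the trisubstituted olefins are inert.

**C15 carbinol half (C22'–C33') and the C30 sulfone**

Step 11
Reactants: 15 (2E,6E)-farnesol
Product: 16 (2S,3S)-2,3-epoxyfarnesol
Conditions: Ti(OiPr)4 (cat.), L-(+)-diethyl tartrate (cat.), t-BuOOH, 4 Å MS, CH2Cl2, −20 °C
Reagents that add atoms: tert-butyl hydroperoxide, CC(C)(C)OO
Why: Sharpless asymmetric epoxidation, in which only the allylic-alcohol olefin reacts and the L-(+)-tartrate–titanium catalyst delivers oxygen to the face that gives the (2S,3S)-epoxide, fixing the future C24' oxygen-bearing centre.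

Step 12
Reactants: 16 (2S,3S)-2,3-epoxyfarnesol
Product: 17 (2R,3S)-1-chloro-2,3-epoxy-3,7,11-trimethyldodeca-6,10-diene
Conditions: PPh3, CCl4, NaHCO3, reflux
Reagents that add atoms: carbon tetrachloride, ClC(Cl)(Cl)Cl
Why: Appel chlorination of the primary alcohol under buffered conditions, leaving the epoxide intact; the change of descriptor at C2 is only a change in CIP ranking.

Step 13
Reactants: 17 (2R,3S)-1-chloro-2,3-epoxy-3,7,11-trimethyldodeca-6,10-diene
Product: 19 (3S,6E)-3,7,11-trimethyldodeca-6,10-dien-1-yn-3-ol, via chlorovinyl carbinolate 18 (not isolated)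
Conditions: n-BuLi (3.3 equiv), THF, −40 → −20 °C; NH4Cl (aq)
Reagents that add atoms: none
Why: Base-induced double elimination of a 2,3-epoxy chloride (lithiation at the CHCl carbon opens the epoxide to the chlorovinyl alkoxide, and loss of LiCl then gives the acetylide), a known route to propargylic alcohols in which the C3–O bond is never broken, so the Sharpless-derived configuration is retained.

Step 14
Reactants: 19 (3S,6E)-3,7,11-trimethyldodeca-6,10-dien-1-yn-3-ol; 14 (2E,6E,10E)-12-bromo-3,7,11-trimethyldodeca-2,6,10-trien-1-yl phenyl sulfone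
Product: 20 (6E,10S,14E,18E,22E)-2,6,10,14,18,22-hexamethyl-24-(phenylsulfonyl)tetracosa-2,6,14,18,22-pentaen-11-yn-10-ol
Conditions: CuI (20 mol%), K2CO3, n-Bu4NI (cat.), DMF, rt, argon
Reagents that add atoms: none
Why: Copper-catalysed allylation of a terminal alkyne, in which the copper acetylide should substitute the primary allylic bromide at its unhindered CH2 terminus (SN2) to give the skipped enyne; the carbonate is too weak to deprotonate the allyl sulfone or the tertiary alcohol.

Step 15
Reactants: 20 (6E,10S,14E,18E,22E)-2,6,10,14,18,22-hexamethyl-24-(phenylsulfonyl)tetracosa-2,6,14,18,22-pentaen-11-yn-10-ol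
Product: 21 (6E,10S,11E,14E,18E,22E)-2,6,10,14,18,22-hexamethyl-24-(phenylsulfonyl)tetracosa-2,6,11,14,18,22-hexaen-10-ol
Conditions: NaAlH2(OCH2CH2OMe)2, THF, 0 °C → rt; potassium sodium tartrate (aq)
Reagents that add atoms: none
Why: Hydroxyl-directed trans-hydroalumination of a propargylic alcohol, whose cyclic alkenylaluminate gives only the (E)-olefin on protonolysis; isolated olefins and the aryl sulfone are not reduced at this temperature.

**Fragment union and release of the target**

Step 16
Reactants: 21 (6E,10S,11E,14E,18E,22E)-2,6,10,14,18,22-hexamethyl-24-(phenylsulfonyl)tetracosa-2,6,11,14,18,22-hexaen-10-ol; 10 (2S)-2-[(3E,7E)-9-bromo-4,8-dimethylnona-3,7-dien-1-yl]-2,7,8-trimethyl-6-(triisopropylsilyloxy)chroman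
Product: 23 (2S)-2-[(3E,7E,11E,15E,19E,22E,24S,27E)-24-hydroxy-4,8,12,16,20,24,28,32-octamethyl-10-(phenylsulfonyl)tritriaconta-3,7,11,15,19,22,27,31-octaen-1-yl]-2,7,8-trimethyl-6-(triisopropylsilyloxy)chroman (both C10' epimers), via dilithio sulfone 22 (not isolated)
Conditions: n-BuLi (2.1 equiv), THF–DMPU, −78 °C; then 10, −78 → −40 °C
Reagents that add atoms: none
Why: Allylation of an α-sulfonyl carbanion, where the second equivalent of base generates the soft allyl sulfone anion beside the hindered lithium alkoxide and this carbon nucleophile should displace the primary allylic bromide by SN2 to form C9'–C10' with both olefin geometries intact; the new C10' centre is not controlled and is erased in step 17.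

Step 17
Reactants: 23 the C10'-phenylsulfonyl coupling product
Product: 24 (2S)-2-[(3E,7E,11E,15E,19E,22E,24S,27E)-24-hydroxy-4,8,12,16,20,24,28,32-octamethyltritriaconta-3,7,11,15,19,22,27,31-octaen-1-yl]-2,7,8-trimethyl-6-(triisopropylsilyloxy)chroman
Conditions: PdCl2(dppp) (10 mol%), LiBEt3H, THF, 0 °C
Reagents that add atoms: none
Why: Palladium-catalysed reductive desulfonylation, in which zerovalent palladium ionises the allylic sulfone to a π-allyl complex and hydride is delivered to the less substituted terminus C10', so the C11'=C12' olefin should stay trisubstituted and E; the tertiary allylic alkoxide is not a leaving group.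

Step 18
Reactants: 24 the triisopropylsilyl ether of the target
Product: 25 (2S)-2-[(3E,7E,11E,15E,19E,22E,24S,27E)-24-hydroxy-4,8,12,16,20,24,28,32-octamethyltritriaconta-3,7,11,15,19,22,27,31-octaen-1-yl]-2,7,8-trimethylchroman-6-ol
Conditions: Bu4NF, AcOH, THF, 0 °C, argon
Reagents that add atoms: none
Why: Fluoride-mediated cleavage of the aryl silyl ether, buffered with acetic acid so that the electron-rich chromanol is not left as an air-sensitive phenoxide and the acid-labile tertiary allylic alcohol never meets strong acid.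

**Compound list**

1 | 2,3-dimethylhydroquinone | Cc1c(C)c(O)ccc1O | starting material
2 | 2,3-dimethyl-4-(triisopropylsilyloxy)phenol | Cc1c(C)c(O[Si](C(C)C)(C(C)C)C(C)C)ccc1O | intermediate
3 | 6-iodo-2,3-dimethyl-4-(triisopropylsilyloxy)phenol | Cc1c(C)c(O[Si](C(C)C)(C(C)C)C(C)C)cc(I)c1O | intermediate
4 | 6-iodo-2,3-dimethyl-4-(triisopropylsilyloxy)phenyl trifluoromethanesulfonate | Cc1c(C)c(O[Si](C(C)C)(C(C)C)C(C)C)cc(I)c1OS(=O)(=O)C(F)(F)F | intermediate
5 | (S)-(+)-(E)-nerolidol, (3S,6E)-3,7,11-trimethyldodeca-1,6,10-trien-3-ol | CC(C)=CCC/C(C)=C/CC[C@](C)(O)C=C | starting material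
6 | 9-[(3R,6E)-3-hydroxy-3,7,11-trimethyldodeca-6,10-dien-1-yl]-9-borabicyclo[3.3.1]nonane (carbinol geometry of 5; the descriptor R arises only from CIP ranking) | CC(C)=CCC/C(C)=C/CC[C@](C)(O)CCB1C2CCCC1CCC2 | intermediate (not isolated)
7 | 6-[(3S,6E)-3-hydroxy-3,7,11-trimethyldodeca-6,10-dien-1-yl]-2,3-dimethyl-4-(triisopropylsilyloxy)phenyl trifluoromethanesulfonate | CC(C)=CCC/C(C)=C/CC[C@](C)(O)CCc1cc(O[Si](C(C)C)(C(C)C)C(C)C)c(C)c(C)c1OS(=O)(=O)C(F)(F)F | intermediate
8 | (2S)-2-[(3E)-4,8-dimethylnona-3,7-dien-1-yl]-2,7,8-trimethyl-6-(triisopropylsilyloxy)chroman | CC(C)=CCC/C(C)=C/CC[C@@]1(C)CCc2cc(O[Si](C(C)C)(C(C)C)C(C)C)c(C)c(C)c2O1 | intermediate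
9 | (2E,6E)-2,6-dimethyl-9-[(2S)-2,7,8-trimethyl-6-(triisopropylsilyloxy)chroman-2-yl]nona-2,6-dien-1-ol | OC/C(C)=C/CC/C(C)=C/CC[C@@]1(C)CCc2cc(O[Si](C(C)C)(C(C)C)C(C)C)c(C)c(C)c2O1 | intermediate
10 | (2S)-2-[(3E,7E)-9-bromo-4,8-dimethylnona-3,7-dien-1-yl]-2,7,8-trimethyl-6-(triisopropylsilyloxy)chroman | BrC/C(C)=C/CC/C(C)=C/CC[C@@]1(C)CCc2cc(O[Si](C(C)C)(C(C)C)C(C)C)c(C)c(C)c2O1 | intermediate
11 | (2E,6E)-farnesyl bromide | CC(C)=CCC/C(C)=C/CC/C(C)=C/CBr | starting material
12 | (2E,6E)-farnesyl phenyl sulfone | CC(C)=CCC/C(C)=C/CC/C(C)=C/CS(=O)(=O)c1ccccc1 | intermediate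
13 | (2E,6E,10E)-2,6,10-trimethyl-12-(phenylsulfonyl)dodeca-2,6,10-trien-1-ol | OC/C(C)=C/CC/C(C)=C/CC/C(C)=C/CS(=O)(=O)c1ccccc1 | intermediate
14 | (2E,6E,10E)-12-bromo-3,7,11-trimethyldodeca-2,6,10-trien-1-yl phenyl sulfone | BrC/C(C)=C/CC/C(C)=C/CC/C(C)=C/CS(=O)(=O)c1ccccc1 | intermediate
15 | (2E,6E)-farnesol | CC(C)=CCC/C(C)=C/CC/C(C)=C/CO | starting material
16 | (2S,3S)-2,3-epoxyfarnesol (trans-epoxide; CH2OH and the C4 chain on opposite faces) | CC(C)=CCC/C(C)=C/CC[C@]1(C)O[C@H]1CO | intermediate
17 | (2R,3S)-1-chloro-2,3-epoxy-3,7,11-trimethyldodeca-6,10-diene (farnesol numbering; same geometry as 16) | CC(C)=CCC/C(C)=C/CC[C@]1(C)O[C@H]1CCl | intermediate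
18 | (3S,6E)-1-chloro-3,7,11-trimethyldodeca-1,6,10-trien-3-ol, present as its lithium alkoxide (chloroalkene geometry not defined) | CC(C)=CCC/C(C)=C/CC[C@](C)(O)C=CCl | intermediate (not isolated)
19 | (3S,6E)-3,7,11-trimethyldodeca-6,10-dien-1-yn-3-ol | CC(C)=CCC/C(C)=C/CC[C@](C)(O)C#C | intermediate
20 | (6E,10S,14E,18E,22E)-2,6,10,14,18,22-hexamethyl-24-(phenylsulfonyl)tetracosa-2,6,14,18,22-pentaen-11-yn-10-ol | CC(C)=CCC/C(C)=C/CC[C@](C)(O)C#CC/C(C)=C/CC/C(C)=C/CC/C(C)=C/CS(=O)(=O)c1ccccc1 | intermediate
21 | (6E,10S,11E,14E,18E,22E)-2,6,10,14,18,22-hexamethyl-24-(phenylsulfonyl)tetracosa-2,6,11,14,18,22-hexaen-10-ol | CC(C)=CCC/C(C)=C/CC[C@](C)(O)/C=C/C/C(C)=C/CC/C(C)=C/CC/C(C)=C/CS(=O)(=O)c1ccccc1 | intermediate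
22 | dilithio derivative of 21 (lithium alkoxide at O–C10 and α-sulfonyl carbanion at C24) | CC(C)=CCC/C(C)=C/CC[C@](C)([O-])/C=C/C/C(C)=C/CC/C(C)=C/CC/C(C)=C/[CH-]S(=O)(=O)c1ccccc1.[Li+].[Li+] | intermediate (not isolated)
23 | (2S)-2-[(3E,7E,11E,15E,19E,22E,24S,27E)-24-hydroxy-4,8,12,16,20,24,28,32-octamethyl-10-(phenylsulfonyl)tritriaconta-3,7,11,15,19,22,27,31-octaen-1-yl]-2,7,8-trimethyl-6-(triisopropylsilyloxy)chroman, both C10' epimers | CC(C)=CCC/C(C)=C/CC[C@](C)(O)/C=C/C/C(C)=C/CC/C(C)=C/CC/C(C)=C/C(C/C(C)=C/CC/C(C)=C/CC[C@@]1(C)CCc2cc(O[Si](C(C)C)(C(C)C)C(C)C)c(C)c(C)c2O1)S(=O)(=O)c1ccccc1 | intermediate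
24 | (2S)-2-[(3E,7E,11E,15E,19E,22E,24S,27E)-24-hydroxy-4,8,12,16,20,24,28,32-octamethyltritriaconta-3,7,11,15,19,22,27,31-octaen-1-yl]-2,7,8-trimethyl-6-(triisopropylsilyloxy)chroman | CC(C)=CCC/C(C)=C/CC[C@](C)(O)/C=C/C/C(C)=C/CC/C(C)=C/CC/C(C)=C/CC/C(C)=C/CC/C(C)=C/CC[C@@]1(C)CCc2cc(O[Si](C(C)C)(C(C)C)C(C)C)c(C)c(C)c2O1 | intermediate
25 | (2S)-2-[(3E,7E,11E,15E,19E,22E,24S,27E)-24-hydroxy-4,8,12,16,20,24,28,32-octamethyltritriaconta-3,7,11,15,19,22,27,31-octaen-1-yl]-2,7,8-trimethylchroman-6-ol (CNP0323443.2) | CC(C)=CCC/C(C)=C/CC[C@](C)(O)/C=C/C/C(C)=C/CC/C(C)=C/CC/C(C)=C/CC/C(C)=C/CC/C(C)=C/CC[C@@]1(C)CCc2cc(O)c(C)c(C)c2O1 | target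

**Step count**

Total: 18 steps. Longest linear sequence: 10 steps (steps 1–7, then 16–18, from 2,3-dimethylhydroquinone).

**Steps most likely to fail**

1. Step 5. Carbonate or alkoxide may cleave the triflate at sulfur, or the arylpalladium may be reduced, faster than the hindered, electron-rich C8a centre undergoes C–O reductive elimination. The fallback makes the same O1–C8a bond by quinone ketal chemistry and sets out from 7. Bu4NF followed by aqueous Et4NOH in dioxane would remove the silyl ether and the triflate to give the hydroquinone carbinol F1, which Ag2O in ether would oxidise to the benzoquinone carbinol F2. With HC(OMe)3 and MeOH under catalytic p-TsOH the tertiary hydroxyl adds to the C8a carbonyl and the hemiketal is trapped as the cyclic 8a-methoxy ketal F3, with the C2–O bond untouched and so retained. Reduction with ascorbic acid in aqueous THF expels methanol and gives the chromanol F4, and TIPSCl with imidazole returns to the route at 8.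

2. Step 14. The copper acetylide may attack the γ-carbon of the allylic bromide (allylic transposition to a branched isomer) or dimerise oxidatively. The fallback sets out from 19. Hydrostannation with Bu3SnH under PdCl2(PPh3)2 catalysis in THF at 0 °C should give the distal (E)-vinylstannane F5. Stille coupling of this with 14 (Pd2(dba)3, AsPh3, NMP, 40 °C) joins C21'–C22' at the unhindered allyl terminus with the E-olefin already in place. It comes back to the route at 21, bypassing 20 and the hydride reduction.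

3. Step 6. Allylic oxidation may spread to the methylene groups flanking the internal C3'=C4' olefin or run on to the aldehyde, eroding site selectivity and conversion. The fallback sets out from 8. Cross-metathesis of the sterically exposed isopropylidene terminus with methacrolein (second-generation Hoveyda–Grubbs catalyst, CH2Cl2, 40 °C) would give the (E)-enal F6 with loss of 2-methylpropene. Luche reduction (NaBH4, CeCl3·7H2O, MeOH, 0 °C) then returns to the route at 9.

**Further compounds**

F1 | step 5 | 2-[(3S,6E)-3-hydroxy-3,7,11-trimethyldodeca-6,10-dien-1-yl]-5,6-dimethylbenzene-1,4-diol | CC(C)=CCC/C(C)=C/CC[C@](C)(O)CCc1cc(O)c(C)c(C)c1O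
F2 | step 5 | 2-[(3S,6E)-3-hydroxy-3,7,11-trimethyldodeca-6,10-dien-1-yl]-5,6-dimethyl-1,4-benzoquinone | CC(C)=CCC/C(C)=C/CC[C@](C)(O)CCC1=CC(=O)C(C)=C(C)C1=O
F3 | step 5 | (2S)-2-[(3E)-4,8-dimethylnona-3,7-dien-1-yl]-8a-methoxy-2,7,8-trimethyl-2,3,4,8a-tetrahydrochromen-6-one (both C8a epimers) | CC(C)=CCC/C(C)=C/CC[C@@]1(C)CCC2=CC(=O)C(C)=C(C)C2(OC)O1
F4 | step 5 | (2S)-2-[(3E)-4,8-dimethylnona-3,7-dien-1-yl]-2,7,8-trimethylchroman-6-ol | CC(C)=CCC/C(C)=C/CC[C@@]1(C)CCc2cc(O)c(C)c(C)c2O1
F5 | step 14 | (1E,3S,6E)-3,7,11-trimethyl-1-(tributylstannyl)dodeca-1,6,10-trien-3-ol | CC(C)=CCC/C(C)=C/CC[C@](C)(O)/C=C/[Sn](CCCC)(CCCC)CCCC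
F6 | step 6 | (2E,6E)-2,6-dimethyl-9-[(2S)-2,7,8-trimethyl-6-(triisopropylsilyloxy)chroman-2-yl]nona-2,6-dienal | O=C/C(C)=C/CC/C(C)=C/CC[C@@]1(C)CCc2cc(O[Si](C(C)C)(C(C)C)C(C)C)c(C)c(C)c2O1
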